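The route rests on the C4–C5 disconnection of the cyclohexane ring C3a–C4–C5–C6–C7–C7a (hydrindane numbering; C1 bears the side chain, C7a the angular methyl). The key step exploits the gem-dimethyl quaternary carbon C4 next to ring-fusion C3a: hydrogen-atom transfer to an isopropenyl group creates one of its methyls and a tertiary C4 radical, which closes the six-membered ring onto an allyl arm in one reductive operation, leaving no functionality behind. The precursor is a monocyclic trans-2-allyl-2-methyl-3-isopropenylcyclopentanone from a three-component coupling that pre-sets the trans fusion. Cyclopentane and lactone rings are bought; the side chain is attached afterwards by alkenyl triflate/aldehyde coupling.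

Key step: step 4

Remark: the facial senses quoted for the catalyst-controlled steps 1 and 2 follow the accepted models for these catalyst classes; should one be reversed, the antipodal ligand or catalyst would be used.

Step 1
Reactants: 1 furan-2(5H)-one; 2 (E)-2-(2-ethoxyethenyl)-4,4,5,5-tetramethyl-1,3,2-dioxaborolane
Product: 4 (R)-2-(5-oxooxolan-3-yl)acetaldehyde, via enol ether 3 (not isolated)
Conditions: Rh(acac)(C2H4)2 (3 mol %), (S)-BINAP, KOH (cat.), dioxane/H2O, 60 °C; then 1 M HCl, THF, rt
Reagents that add atoms: water, O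
Why: Hayashi–Miyaura reaction, in which the alkenylrhodium species adds to C4 of the butenolide on the face selected by (S)-BINAP (sense by analogy with cyclic enones) and so sets the lactone stereocentre, after which dilute acid hydrolyses the enol ether to the aldehyde without touching the lactone.

Step 2
Reactants: 4 (R)-2-(5-oxooxolan-3-yl)acetaldehyde
Product: 6 (2S)-3-[(tert-butyldimethylsilyl)oxy]-2-[(3S)-5-oxooxolan-3-yl]propanal, via hydroxy aldehyde 5 (not isolated)
Conditions: 37% aq. HCHO, (R)-α,α-diphenylprolinol trimethylsilyl ether (20 mol %), pH 7 phosphate buffer, toluene, rt; extraction; then TBSCl, imidazole, CH2Cl2, 0 °C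
Reagents that add atoms: formaldehyde, C=O; tert-butyldimethylsilyl chloride, CC(C)(C)[Si](C)(C)Cl
Why: Enamine-catalysed cross-aldol reaction with formaldehyde (α-hydroxymethylation), in which the bulky group of the (R)-catalyst shields one enamine face and sets C2 under catalyst control, and immediate silylation of the crude β-hydroxy aldehyde should prevent dehydration and epimerization.

Step 3
Reactants: 7 2-methylcyclopent-2-en-1-one; 8 isopropenylmagnesium bromide; 9 allyl iodide
Product: 11 (2S,3S)-2-allyl-2-methyl-3-(prop-1-en-2-yl)cyclopentan-1-one, via magnesium enolate 10 (not isolated)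
Conditions: 8, CuBr·SMe2 (5 mol %), BINOL/bis(1-phenylethyl)amine phosphoramidite ligand (6 mol %, the enantiomer that gives 11), 2-MeTHF/Et2O, −78 °C; then 9, DMPU, −78 → 0 °C
Reagents that add atoms: none
Why: Copper-catalysed asymmetric conjugate addition with enolate trapping (three-component coupling), in which the chiral ligand sets C3 and the enolate is allylated at C2 anti to the new isopropenyl group, so that allyl and isopropenyl end up trans (the future trans ring fusion) and the methyl cis to isopropenyl.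

Step 4
Reactants: 11 (2S,3S)-2-allyl-2-methyl-3-(prop-1-en-2-yl)cyclopentan-1-one
Product: 12 (3aS,7aS)-4,4,7a-trimethyloctahydro-1H-inden-1-one
Conditions: Mn(dpm)3 (dpm = dipivaloylmethanate, 10 mol %), PhSiH3 (slow addition), t-BuOOH, i-PrOH (0.01 M), 22 °C
Reagents that add atoms: none
Why: The trivalent manganese hydride formed from Mn(dpm)3 and PhSiH3 transfers a hydrogen atom to the CH2 terminus of the isopropenyl group (Markovnikov), so that this carbon becomes the second methyl of C4 and C4 becomes a tertiary radical; the radical adds to the terminal carbon of the allyl group (new C4–C5 bond) and the resulting secondary C6 radical is quenched by a second hydrogen-atom transfer. The closest known reaction type is MHAT (Mukaiyama-type) radical hydrogenation of alkenes with an interposed radical cyclization, as in MHAT-initiated diene and polyene cyclizations. The cyclohexane ring (C3a, C4, C5, C6, C7, C7a) closes in the 6-endo-trig mode. No new stereocentre is formed (C4 carries two methyls, C5 to C7 are CH2); the trans ring fusion is inherited from the 2,3-trans arrangement of the two arms in 11. The step needs (a) hydrogen-atom transfer to the 1,1-disubstituted and not the monosubstituted alkene, secured by the faster formation of a tertiary radical, (b) 6-endo and not 5-exo closure, secured because 5-exo would give a strained trans-fused bicyclo[3.3.0]octane and would attack the hindered internal alkene carbon, and (c) cyclization before the second hydrogen-atom transfer, favoured by high dilution and slow addition of the silane.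

Step 5
Reactants: 12 (3aS,7aS)-4,4,7a-trimethyloctahydro-1H-inden-1-one
Product: 14 (3aS,7aS)-4,4,7a-trimethyl-3a,4,5,6,7,7a-hexahydro-3H-inden-1-yl trifluoromethanesulfonate, via potassium enolate 13 (not isolated)
Conditions: KN(SiMe3)2, THF, −78 °C; then PhNTf2, −78 → 0 °C
Reagents that add atoms: N-phenylbis(trifluoromethanesulfonimide), O=S(=O)(N(c1ccccc1)S(=O)(=O)C(F)(F)F)C(F)(F)F
Why: Enol triflate formation, regiospecific because the ketone can enolize only toward C2 (C7a is quaternary), followed by O-sulfonylation of the single enolate.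

Step 6
Reactants: 14 (3aS,7aS)-4,4,7a-trimethyl-3a,4,5,6,7,7a-hexahydro-3H-inden-1-yl trifluoromethanesulfonate; 6 (2S)-3-[(tert-butyldimethylsilyl)oxy]-2-[(3S)-5-oxooxolan-3-yl]propanal
Product: 15 (4S)-4-[(2S)-3-[(tert-butyldimethylsilyl)oxy]-1-hydroxy-1-[(3aS,7aS)-4,4,7a-trimethyl-3a,4,5,6,7,7a-hexahydro-3H-inden-1-yl]propan-2-yl]oxolan-2-one (both carbinol epimers)
Conditions: CrCl2 (4 equiv), NiCl2 (2 mol %), DMF, rt
Reagents that add atoms: none
Why: Nozaki–Hiyama–Kishi reaction, in which the alkenylchromium species formed from the hindered enol triflate under NiCl2 catalysis adds chemoselectively to the aldehyde under non-basic conditions (lactone, silyl ether and the α-stereocentre of 6 untouched); the new carbinol centre is not controlled and is removed in step 7.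

Step 7
Reactants: 15 (4S)-4-[(2S)-3-[(tert-butyldimethylsilyl)oxy]-1-hydroxy-1-[(3aS,7aS)-4,4,7a-trimethyl-3a,4,5,6,7,7a-hexahydro-3H-inden-1-yl]propan-2-yl]oxolan-2-one
Product: 16 (4S)-4-[(2S)-3-[(tert-butyldimethylsilyl)oxy]-1-oxo-1-[(3aS,7aS)-4,4,7a-trimethyl-3a,4,5,6,7,7a-hexahydro-3H-inden-1-yl]propan-2-yl]oxolan-2-one
Conditions: Dess–Martin periodinane, CH2Cl2, 0 °C → rt
Reagents that add atoms: none
Why: Dess–Martin oxidation of the allylic alcohol under neutral conditions should converge both carbinol epimers on one enone without epimerizing the adjacent stereocentre.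

Step 8
Reactants: 16 (4S)-4-[(2S)-3-[(tert-butyldimethylsilyl)oxy]-1-oxo-1-[(3aS,7aS)-4,4,7a-trimethyl-3a,4,5,6,7,7a-hexahydro-3H-inden-1-yl]propan-2-yl]oxolan-2-one
Product: 17 (4S)-4-[(2S)-3-[(tert-butyldimethylsilyl)oxy]-1-oxo-1-[(1S,3aS,7aS)-4,4,7a-trimethyloctahydro-1H-inden-1-yl]propan-2-yl]oxolan-2-one
Conditions: H2 (1 atm), 10% Pd/C, EtOAc, rt
Reagents that add atoms: none
Why: Heterogeneous hydrogenation of the enone C1=C2 bond, with hydrogen delivered from the face opposite the angular C7a methyl (as for steroidal 16-en-20-ones), which sets C1 with the acyl group cis to that methyl.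

Step 9
Reactants: 17 (4S)-4-[(2S)-3-[(tert-butyldimethylsilyl)oxy]-1-oxo-1-[(1S,3aS,7aS)-4,4,7a-trimethyloctahydro-1H-inden-1-yl]propan-2-yl]oxolan-2-one
Product: 18 (4S)-4-[(2R)-1-[(tert-butyldimethylsilyl)oxy]-3-[(1R,3aS,7aS)-4,4,7a-trimethyloctahydro-1H-inden-1-yl]but-3-en-2-yl]oxolan-2-one
Conditions: Zn, CH2Br2, TiCl4, THF/CH2Cl2, 0 °C → rt
Reagents that add atoms: dibromomethane, BrCBr
Why: Takai–Lombardo methylenation, whose non-basic titanium–zinc methylene reagent should olefinate the hindered, enolizable ketone in the presence of the lactone and silyl ether without epimerizing the two α-stereocentres.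

Step 10
Reactants: 18 (4S)-4-[(2R)-1-[(tert-butyldimethylsilyl)oxy]-3-[(1R,3aS,7aS)-4,4,7a-trimethyloctahydro-1H-inden-1-yl]but-3-en-2-yl]oxolan-2-one
Product: 20 (2R)-2-[(3S)-5-oxooxolan-3-yl]-3-[(1R,3aS,7aS)-4,4,7a-trimethyloctahydro-1H-inden-1-yl]but-3-en-1-yl acetate, via primary alcohol 19 (not isolated)
Conditions: HF·pyridine, THF/pyridine, 0 °C → rt; work-up; then Ac2O, pyridine, DMAP (cat.), CH2Cl2, 0 °C
Reagents that add atoms: acetic anhydride, CC(=O)OC(C)=O
Why: Fluoride cleavage of the primary silyl ether (lactone and alkene inert) followed by DMAP-catalysed acetylation of the primary alcohol, with no stereocentre affected.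

Compound list
1 | furan-2(5H)-one | O=C1OCC=C1 | starting material
2 | (E)-2-(2-ethoxyethenyl)-4,4,5,5-tetramethyl-1,3,2-dioxaborolane | CCO/C=C/B1OC(C)(C)C(C)(C)O1 | starting material
3 | (S)-4-[(E)-2-ethoxyethenyl]oxolan-2-one | CCO/C=C/[C@H]1COC(=O)C1 | intermediate (not isolated)
4 | (R)-2-(5-oxooxolan-3-yl)acetaldehyde | O=CC[C@H]1COC(=O)C1 | intermediate
5 | (2S)-3-hydroxy-2-[(3S)-5-oxooxolan-3-yl]propanal | O=C[C@H](CO)[C@H]1COC(=O)C1 | intermediate (not isolated)
6 | (2S)-3-[(tert-butyldimethylsilyl)oxy]-2-[(3S)-5-oxooxolan-3-yl]propanal | O=C[C@H](CO[Si](C)(C)C(C)(C)C)[C@H]1COC(=O)C1 | intermediate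
7 | 2-methylcyclopent-2-en-1-one | CC1=CCCC1=O | starting material
8 | isopropenylmagnesium bromide | CC(=C)[Mg]Br | starting material
9 | allyl iodide | C=CCI | starting material
10 | bromomagnesium (S)-2-methyl-3-(prop-1-en-2-yl)cyclopent-1-en-1-olate | CC1=C(O[Mg]Br)CC[C@H]1C(C)=C | intermediate (not isolated)
11 | (2S,3S)-2-allyl-2-methyl-3-(prop-1-en-2-yl)cyclopentan-1-one | O=C1CC[C@@H](C(C)=C)[C@]1(C)CC=C | intermediate
12 | (3aS,7aS)-4,4,7a-trimethyloctahydro-1H-inden-1-one | O=C1CC[C@H]2C(C)(C)CCC[C@]12C | intermediate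
13 | potassium (3aS,7aS)-4,4,7a-trimethyl-3a,4,5,6,7,7a-hexahydro-3H-inden-1-olate | [K+].[O-]C1=CC[C@H]2C(C)(C)CCC[C@]12C | intermediate (not isolated)
14 | (3aS,7aS)-4,4,7a-trimethyl-3a,4,5,6,7,7a-hexahydro-3H-inden-1-yl trifluoromethanesulfonate | O=S(=O)(OC1=CC[C@H]2C(C)(C)CCC[C@]12C)C(F)(F)F | intermediate
15 | (4S)-4-[(2S)-3-[(tert-butyldimethylsilyl)oxy]-1-hydroxy-1-[(3aS,7aS)-4,4,7a-trimethyl-3a,4,5,6,7,7a-hexahydro-3H-inden-1-yl]propan-2-yl]oxolan-2-one (both carbinol epimers) | OC(C1=CC[C@H]2C(C)(C)CCC[C@]12C)[C@H](CO[Si](C)(C)C(C)(C)C)[C@H]1COC(=O)C1 | intermediate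
16 | (4S)-4-[(2S)-3-[(tert-butyldimethylsilyl)oxy]-1-oxo-1-[(3aS,7aS)-4,4,7a-trimethyl-3a,4,5,6,7,7a-hexahydro-3H-inden-1-yl]propan-2-yl]oxolan-2-one | O=C(C1=CC[C@H]2C(C)(C)CCC[C@]12C)[C@H](CO[Si](C)(C)C(C)(C)C)[C@H]1COC(=O)C1 | intermediate
17 | (4S)-4-[(2S)-3-[(tert-butyldimethylsilyl)oxy]-1-oxo-1-[(1S,3aS,7aS)-4,4,7a-trimethyloctahydro-1H-inden-1-yl]propan-2-yl]oxolan-2-one | O=C([C@H]1CC[C@H]2C(C)(C)CCC[C@]12C)[C@H](CO[Si](C)(C)C(C)(C)C)[C@H]1COC(=O)C1 | intermediate
18 | (4S)-4-[(2R)-1-[(tert-butyldimethylsilyl)oxy]-3-[(1R,3aS,7aS)-4,4,7a-trimethyloctahydro-1H-inden-1-yl]but-3-en-2-yl]oxolan-2-one | C=C([C@H]1CC[C@H]2C(C)(C)CCC[C@]12C)[C@H](CO[Si](C)(C)C(C)(C)C)[C@H]1COC(=O)C1 | intermediate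
19 | (4S)-4-[(2R)-1-hydroxy-3-[(1R,3aS,7aS)-4,4,7a-trimethyloctahydro-1H-inden-1-yl]but-3-en-2-yl]oxolan-2-one | C=C([C@H]1CC[C@H]2C(C)(C)CCC[C@]12C)[C@H](CO)[C@H]1COC(=O)C1 | intermediate (not isolated)
20 | (2R)-2-[(3S)-5-oxooxolan-3-yl]-3-[(1R,3aS,7aS)-4,4,7a-trimethyloctahydro-1H-inden-1-yl]but-3-en-1-yl acetate (CNP0191918.2) | C=C([C@H]1CC[C@H]2C(C)(C)CCC[C@]12C)[C@H](COC(C)=O)[C@H]1COC(=O)C1 | target

Total step count: 10. Longest linear sequence: 8 steps (steps 3 to 10, from 7); the aldehyde branch (steps 1 and 2) joins at step 6.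

Steps most likely to fail

Step 4 (key step). The slow 6-endo closure may lose to a premature second hydrogen-atom transfer, which would simply hydrogenate the isopropenyl group, and hydrogen-atom transfer to the allyl group may compete. The fallback sets out from magnesium enolate 10 (generated from 7 and 8 as in step 3) and comes back to the route at 12. The enolate would be alkylated with 3-bromo-2-(phenylsulfonyl)prop-1-ene instead of 9 to give (2S,3S)-2-methyl-2-[2-(phenylsulfonyl)prop-2-en-1-yl]-3-(prop-1-en-2-yl)cyclopentan-1-one F1. Fe(acac)3/PhSiH3 in EtOH at 60 °C should then close the ring by a fast, polarity-matched 6-endo Giese addition of the C4 radical to the vinyl sulfone, giving (3aS,7aS)-4,4,7a-trimethyl-6-(phenylsulfonyl)octahydro-1H-inden-1-one F2 as a mixture of C6 epimers. Sodium amalgam (Na2HPO4, MeOH, −20 °C) would remove the sulfone to give 12.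

Step 3. Enantiofacial control may be insufficient in the copper-catalysed addition of an alkenyl Grignard reagent to the α-methyl enone. The fallback sets out from 7 and comes back at 11. The coupling would be run without chiral ligand (CuI cat., 8, then 9/DMPU), passing through the enolate 10 together with its mirror image bromomagnesium (R)-2-methyl-3-(prop-1-en-2-yl)cyclopent-1-en-1-olate F3. This should give the trans ketone as the racemate, that is 11 together with (2R,3R)-2-allyl-2-methyl-3-(prop-1-en-2-yl)cyclopentan-1-one F4. Preparative chromatography on a chiral stationary phase would then deliver 11 as the single enantiomer.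

Step 9. Steric shielding of the ketone between two branched carbons may make carbonyl methylenation slow, so that Lewis-acid-induced enolization erodes the configuration at the two α-carbons. The fallback sets out from 17 and comes back at 19. Me3SiCH2MgCl/CeCl3 (THF, −78 °C) should add to the ketone in preference to the lactone and give the β-hydroxysilane (4S)-4-[(2S)-1-[(tert-butyldimethylsilyl)oxy]-3-hydroxy-4-(trimethylsilyl)-3-[(1S,3aS,7aS)-4,4,7a-trimethyloctahydro-1H-inden-1-yl]butan-2-yl]oxolan-2-one F5. HF·pyridine would then bring about acid-mediated Peterson elimination and silyl ether cleavage in one operation to give 19, which is acetylated as in the second stage of step 10.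

Further compounds
F1 | step 4 | (2S,3S)-2-methyl-2-[2-(phenylsulfonyl)prop-2-en-1-yl]-3-(prop-1-en-2-yl)cyclopentan-1-one | O=C1CC[C@@H](C(C)=C)[C@]1(C)CC(=C)S(=O)(=O)c1ccccc1
F2 | step 4 | (3aS,7aS)-4,4,7a-trimethyl-6-(phenylsulfonyl)octahydro-1H-inden-1-one | O=C1CC[C@H]2C(C)(C)CC(S(=O)(=O)c3ccccc3)C[C@]12C
F3 | step 3 | bromomagnesium (R)-2-methyl-3-(prop-1-en-2-yl)cyclopent-1-en-1-olate | CC1=C(O[Mg]Br)CC[C@@H]1C(C)=C
F4 | step 3 | (2R,3R)-2-allyl-2-methyl-3-(prop-1-en-2-yl)cyclopentan-1-one | O=C1CC[C@H](C(C)=C)[C@@]1(C)CC=C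
F5 | step 9 | (4S)-4-[(2S)-1-[(tert-butyldimethylsilyl)oxy]-3-hydroxy-4-(trimethylsilyl)-3-[(1S,3aS,7aS)-4,4,7a-trimethyloctahydro-1H-inden-1-yl]butan-2-yl]oxolan-2-one | C[Si](C)(C)CC(O)([C@H]1CC[C@H]2C(C)(C)CCC[C@]12C)[C@H](CO[Si](C)(C)C(C)(C)C)[C@H]1COC(=O)C1
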